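The route reads C6–C7–C8 and the 8-methyl group of ring B (C4a, C5, C6, C7, C8, C8a; octahydronaphthalene numbering, acetyl at C1) as crotonaldehyde. In one flask its β-carbon (C8) is bonded to C8a by iminium-catalysed enantioselective conjugate addition of an alkenyltrifluoroborate, and its carbonyl carbon (C6) to C5 by Wittig olefination; the precursors are three small achiral commercial compounds. The C5=C6 alkene later takes up both oxygens in differentiated form (asymmetric epoxidation, then epoxide opening by the glutaconic acid with inversion at C6), and an intramolecular Diels–Alder reaction finally closes rings A and B and sets the four remaining ring stereocentres.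

Key step: step 1

Remark on the chemistry: (2R)-2-methylbutan-1-ol (17) is assumed to be purchasable in enantiopure form; "future C5, C6, C8" in the steps refers to the target numbering given above.

Step 1
Reactants: 1 (E)-but-2-enal; 2 potassium (E)-prop-1-en-1-yltrifluoroborate; 3 ethyl (triphenylphosphoranylidene)acetate
Product: 5 ethyl (2E,5R,6E)-5-methylocta-2,6-dienoate, via (3R,4E)-3-methylhex-4-enal 4 (not isolated)
Conditions: (2S,5S)-5-benzyl-2-tert-butyl-3-methylimidazolidin-4-one hydrochloride (20 mol%), HF (1 equiv), DME, −20 °C; then NaHCO3, 3, 0 °C to rt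
Reagents that add atoms: none
Why: The secondary amine condenses with 1 to an (E)-iminium ion, one face of which is shielded by the benzyl group, so the alkenyltrifluoroborate attacks the β-carbon from the open face through a β-boryl-stabilised cation that loses BF3 (taken up by fluoride as KBF4), and hydrolysis of the enamine releases aldehyde 4 and the catalyst; the stabilised ylide 3 then olefinates 4 in the same flask. The closest known reaction types are the organocatalytic conjugate addition of vinyl trifluoroborates to enals and the Wittig reaction of stabilised ylides, run here as a one-pot sequence. No ring is closed in this step. The one new stereocentre (future C8) is set by the catalyst, not by the substrate, and is expected to be R with the (2S,5S)-catalyst. The step needs 1,4- over 1,2-addition, which iminium activation secures, and an E alkene, which the ester-stabilised ylide secures. Carrying the volatile, enolisable aldehyde 4 forward without isolation is what makes the two bond formations (future C8–C8a and C5–C6, the latter as a C=C bond) one operation.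

Step 2
Reactants: 5 ethyl (2E,5R,6E)-5-methylocta-2,6-dienoate
Product: 6 (2E,5R,6E)-5-methylocta-2,6-dien-1-ol
Conditions: i-Bu2AlH (2.2 equiv), CH2Cl2, −78 °C; aq. potassium sodium tartrate
Reagents that add atoms: none
Why: Ester reduction by two hydride transfers from i-Bu2AlH at low temperature should give the allylic alcohol without touching the alkenes or the C5 stereocentre.

Step 3
Reactants: 6 (2E,5R,6E)-5-methylocta-2,6-dien-1-ol
Product: 7 [(2S,3S)-3-[(2R,3E)-2-methylpent-3-en-1-yl]oxiran-2-yl]methanol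
Conditions: Ti(O-i-Pr)4 (10 mol%), L-(+)-diethyl tartrate (12 mol%), t-BuOOH, 4 Å molecular sieves, CH2Cl2, −20 °C
Reagents that add atoms: tert-butyl hydroperoxide, CC(C)(C)OO
Why: Sharpless asymmetric epoxidation: the titanium tartrate binds the allylic alcohol, so only its alkene is oxidised, and L-(+)-diethyl tartrate should direct oxygen to the face that gives the (2S,3S)-epoxide under reagent control, which fixes the future C5 configuration.

Step 4
Reactants: 8 but-2-ynoic acid
Product: 10 (2E)-3-iodobut-2-enoic acid, via (2Z)-3-iodobut-2-enoic acid 9 (not isolated)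
Conditions: 57% aq. HI, 90 °C; then neat, 130 °C
Reagents that add atoms: hydrogen iodide, I
Why: Anti hydroiodination of the ynoic acid gives the Z iodide, which is expected to equilibrate on heating to the E isomer with iodine trans to the carboxyl group (thermal alkene isomerisation).

Step 5
Reactants: 10 (2E)-3-iodobut-2-enoic acid
Product: 11 (2E)-5-tert-butoxy-3-methyl-5-oxopent-2-enoic acid
Conditions: BrZnCH2CO2-t-Bu (2.5 equiv), PdCl2(MeCN)2 (5 mol%), DMF/THF, rt
Reagents that add atoms: (2-tert-butoxy-2-oxoethyl)zinc bromide, CC(C)(C)OC(=O)C[Zn]Br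
Why: Negishi coupling of the alkenyl iodide with the Reformatsky zinc reagent proceeds with retention of alkene geometry, so CH2CO2-t-Bu ends up trans to the carboxyl group as the (E)-3-methylglutaconate unit requires.

Step 6
Reactants: 7 [(2S,3S)-3-[(2R,3E)-2-methylpent-3-en-1-yl]oxiran-2-yl]methanol; 11 (2E)-5-tert-butoxy-3-methyl-5-oxopent-2-enoic acid
Product: 12 5-tert-butyl 1-[(2S,3R,5R,6E)-1,2-dihydroxy-5-methyloct-6-en-3-yl] (2E)-3-methylpent-2-enedioate
Conditions: Ti(O-i-Pr)4 (1.5 equiv), CH2Cl2, rt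
Reagents that add atoms: none
Why: Titanium-mediated opening of the 2,3-epoxy alcohol: the metal binds the C1 hydroxyl and the epoxide oxygen and delivers the carboxylate to C3 with inversion, which places the ester oxygen on the future C6 with R configuration and leaves the future C5 oxygen as a free hydroxyl of unchanged configuration.

Step 7
Reactants: 12 5-tert-butyl 1-[(2S,3R,5R,6E)-1,2-dihydroxy-5-methyloct-6-en-3-yl] (2E)-3-methylpent-2-enedioate
Product: 14 5-tert-butyl 1-[(1E,3S,4R,6R,7E)-3-hydroxy-1-iodo-6-methylnona-1,7-dien-4-yl] (2E)-3-methylpent-2-enedioate, via hydroxy aldehyde 13 (not isolated)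
Conditions: TEMPO (10 mol%), PhI(OAc)2, CH2Cl2, rt; then CrCl2, CHI3, THF/dioxane, 0 °C
Reagents that add atoms: iodoform, IC(I)I
Why: Nitroxyl-catalysed oxidation should take the primary hydroxyl in preference to the secondary one, and the crude aldehyde is homologated at once by Takai olefination, whose geminal dichromium reagent should give the E vinyl iodide.

Step 8
Reactants: 14 5-tert-butyl 1-[(1E,3S,4R,6R,7E)-3-hydroxy-1-iodo-6-methylnona-1,7-dien-4-yl] (2E)-3-methylpent-2-enedioate
Product: 15 5-tert-butyl 1-[(1E,3S,4R,6R,7E)-1-iodo-6-methyl-3-(triethylsilyloxy)nona-1,7-dien-4-yl] (2E)-3-methylpent-2-enedioate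
Conditions: Et3SiCl, imidazole, CH2Cl2, 0 °C
Reagents that add atoms: chlorotriethylsilane, CC[Si](Cl)(CC)CC
Why: Silyl ether formation at the only free hydroxyl protects the future C5 oxygen against oxa-Michael addition to the enone of the next steps and against acyl migration.

Step 9
Reactants: 15 5-tert-butyl 1-[(1E,3S,4R,6R,7E)-1-iodo-6-methyl-3-(triethylsilyloxy)nona-1,7-dien-4-yl] (2E)-3-methylpent-2-enedioate
Product: 16 5-tert-butyl 1-[(1E,3S,4R,6R,7E)-1-iodo-6-methyl-9-oxo-3-(triethylsilyloxy)deca-1,7-dien-4-yl] (2E)-3-methylpent-2-enedioate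
Conditions: but-3-en-2-one (5 equiv), second-generation Hoveyda–Grubbs catalyst RuCl2(H2IMes)(=CH-C6H4-2-O-i-Pr) (5 mol%), CH2Cl2, 40 °C
Reagents that add atoms: but-3-en-2-one, CC(=O)C=C
Why: Olefin cross-metathesis replaces the methyl-capped alkene terminus by the acetyl-bearing alkylidene of excess methyl vinyl ketone and should give the E enone, the vinyl iodide and the trisubstituted enoate being poor metathesis partners.

Step 10
Reactants: 17 (2R)-2-methylbutan-1-ol
Product: 19 (1E,3R)-1-iodo-3-methylpent-1-ene, via (2R)-2-methylbutanal 18 (not isolated)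
Conditions: TEMPO (cat.), PhI(OAc)2, CH2Cl2, 0 °C to rt; then CrCl2, CHI3, THF, 0 °C
Reagents that add atoms: iodoform, IC(I)I
Why: Base-free nitroxyl oxidation avoids epimerisation of the α-stereocentre, and Takai olefination of the crude aldehyde should give the E vinyl iodide that carries the purchased sec-butyl stereocentre.

Step 11
Reactants: 16 5-tert-butyl 1-[(1E,3S,4R,6R,7E)-1-iodo-6-methyl-9-oxo-3-(triethylsilyloxy)deca-1,7-dien-4-yl] (2E)-3-methylpent-2-enedioate; 19 (1E,3R)-1-iodo-3-methylpent-1-ene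
Product: 21 5-tert-butyl 1-[(3E,5R,7R,8S,9E,11E,13R)-5,13-dimethyl-2-oxo-8-(triethylsilyloxy)pentadeca-3,9,11-trien-7-yl] (2E)-3-methylpent-2-enedioate, via alkenylzinc chloride 20 (not isolated)
Conditions: 19, t-BuLi (2.1 equiv), Et2O, −78 °C; ZnCl2, THF; then 16, Pd(PPh3)4 (5 mol%), THF, 0 °C to rt
Reagents that add atoms: none
Why: Negishi coupling: iodine–lithium exchange and transmetalation to zinc proceed with retention, and the alkenylzinc should couple with the vinyl iodide under zerovalent palladium catalysis with retention at both alkenes to give the (E,E)-diene without attacking the enone or the esters.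

Step 12
Reactants: 21 5-tert-butyl 1-[(3E,5R,7R,8S,9E,11E,13R)-5,13-dimethyl-2-oxo-8-(triethylsilyloxy)pentadeca-3,9,11-trien-7-yl] (2E)-3-methylpent-2-enedioate
Product: 22 1-[(1S,2S,4aR,5S,6R,8R,8aS)-1-acetyl-2-[(2R)-butan-2-yl]-8-methyl-5-(triethylsilyloxy)-1,2,4a,5,6,7,8,8a-octahydronaphthalen-6-yl] 5-tert-butyl (2E)-3-methylpent-2-enedioate
Conditions: toluene, 2,6-di-tert-butyl-4-methylphenol (cat.), 100 °C
Reagents that add atoms: none
Why: Intramolecular Diels–Alder reaction: the (E,E)-diene and the (E)-enone should combine through the endo transition state with a chair-like tether that keeps the C8 methyl and C5 silyloxy groups equatorial, which gives the trans-fused decalin and sets C1, C2, C4a and C8a in one suprafacial event (sec-butyl cis to acetyl, acetyl trans to C8).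

Step 13
Reactants: 22 1-[(1S,2S,4aR,5S,6R,8R,8aS)-1-acetyl-2-[(2R)-butan-2-yl]-8-methyl-5-(triethylsilyloxy)-1,2,4a,5,6,7,8,8a-octahydronaphthalen-6-yl] 5-tert-butyl (2E)-3-methylpent-2-enedioate
Product: 23 (3E)-5-{[(1S,2S,4aR,5S,6R,8R,8aS)-1-acetyl-2-[(2R)-butan-2-yl]-5-hydroxy-8-methyl-1,2,4a,5,6,7,8,8a-octahydronaphthalen-6-yl]oxy}-3-methyl-5-oxopent-3-enoic acid
Conditions: CF3CO2H/CH2Cl2/H2O (20:78:2), 0 °C to rt
Reagents that add atoms: none
Why: Acidolysis: trifluoroacetic acid should remove the tert-butyl group as 2-methylpropene and cleave the triethylsilyl ether, while the secondary ester, the ketone and both alkenes are stable.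

Compound list
1 | (E)-but-2-enal (crotonaldehyde) | C/C=C/C=O | starting material
2 | potassium (E)-prop-1-en-1-yltrifluoroborate | C/C=C/[B-](F)(F)F.[K+] | starting material
3 | ethyl (triphenylphosphoranylidene)acetate | CCOC(=O)C=P(c1ccccc1)(c1ccccc1)c1ccccc1 | starting material
4 | (3R,4E)-3-methylhex-4-enal | O=CC[C@@H](C)/C=C/C | intermediate
5 | ethyl (2E,5R,6E)-5-methylocta-2,6-dienoate | CCOC(=O)/C=C/C[C@@H](C)/C=C/C | intermediate
6 | (2E,5R,6E)-5-methylocta-2,6-dien-1-ol | OC/C=C/C[C@@H](C)/C=C/C | intermediate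
7 | [(2S,3S)-3-[(2R,3E)-2-methylpent-3-en-1-yl]oxiran-2-yl]methanol | OC[C@@H]1O[C@H]1C[C@@H](C)/C=C/C | intermediate
8 | but-2-ynoic acid | CC#CC(=O)O | starting material
9 | (2Z)-3-iodobut-2-enoic acid | OC(=O)/C=C(/C)I | intermediate
10 | (2E)-3-iodobut-2-enoic acid | OC(=O)/C=C(\C)I | intermediate
11 | (2E)-5-tert-butoxy-3-methyl-5-oxopent-2-enoic acid | OC(=O)/C=C(\C)CC(=O)OC(C)(C)C | intermediate
12 | 5-tert-butyl 1-[(2S,3R,5R,6E)-1,2-dihydroxy-5-methyloct-6-en-3-yl] (2E)-3-methylpent-2-enedioate | OC[C@H](O)[C@H](OC(=O)/C=C(\C)CC(=O)OC(C)(C)C)C[C@@H](C)/C=C/C | intermediate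
13 | 5-tert-butyl 1-[(2R,3R,5R,6E)-2-hydroxy-5-methyl-1-oxooct-6-en-3-yl] (2E)-3-methylpent-2-enedioate (hydroxy aldehyde) | O=C[C@H](O)[C@H](OC(=O)/C=C(\C)CC(=O)OC(C)(C)C)C[C@@H](C)/C=C/C | intermediate
14 | 5-tert-butyl 1-[(1E,3S,4R,6R,7E)-3-hydroxy-1-iodo-6-methylnona-1,7-dien-4-yl] (2E)-3-methylpent-2-enedioate | I/C=C/[C@H](O)[C@H](OC(=O)/C=C(\C)CC(=O)OC(C)(C)C)C[C@@H](C)/C=C/C | intermediate
15 | 5-tert-butyl 1-[(1E,3S,4R,6R,7E)-1-iodo-6-methyl-3-(triethylsilyloxy)nona-1,7-dien-4-yl] (2E)-3-methylpent-2-enedioate | I/C=C/[C@H](O[Si](CC)(CC)CC)[C@H](OC(=O)/C=C(\C)CC(=O)OC(C)(C)C)C[C@@H](C)/C=C/C | intermediate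
16 | 5-tert-butyl 1-[(1E,3S,4R,6R,7E)-1-iodo-6-methyl-9-oxo-3-(triethylsilyloxy)deca-1,7-dien-4-yl] (2E)-3-methylpent-2-enedioate | I/C=C/[C@H](O[Si](CC)(CC)CC)[C@H](OC(=O)/C=C(\C)CC(=O)OC(C)(C)C)C[C@@H](C)/C=C/C(C)=O | intermediate
17 | (2R)-2-methylbutan-1-ol | CC[C@@H](C)CO | starting material
18 | (2R)-2-methylbutanal | CC[C@@H](C)C=O | intermediate
19 | (1E,3R)-1-iodo-3-methylpent-1-ene | CC[C@@H](C)/C=C/I | intermediate
20 | chloro[(1E,3R)-3-methylpent-1-en-1-yl]zinc (alkenylzinc chloride) | CC[C@@H](C)/C=C/[Zn]Cl | intermediate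
21 | 5-tert-butyl 1-[(3E,5R,7R,8S,9E,11E,13R)-5,13-dimethyl-2-oxo-8-(triethylsilyloxy)pentadeca-3,9,11-trien-7-yl] (2E)-3-methylpent-2-enedioate | CC[C@@H](C)/C=C/C=C/[C@H](O[Si](CC)(CC)CC)[C@H](OC(=O)/C=C(\C)CC(=O)OC(C)(C)C)C[C@@H](C)/C=C/C(C)=O | intermediate
22 | 1-[(1S,2S,4aR,5S,6R,8R,8aS)-1-acetyl-2-[(2R)-butan-2-yl]-8-methyl-5-(triethylsilyloxy)-1,2,4a,5,6,7,8,8a-octahydronaphthalen-6-yl] 5-tert-butyl (2E)-3-methylpent-2-enedioate | CC[C@@H](C)[C@H]1C=C[C@H]2[C@H](O[Si](CC)(CC)CC)[C@H](OC(=O)/C=C(\C)CC(=O)OC(C)(C)C)C[C@@H](C)[C@@H]2[C@H]1C(C)=O | intermediate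
23 | (3E)-5-{[(1S,2S,4aR,5S,6R,8R,8aS)-1-acetyl-2-[(2R)-butan-2-yl]-5-hydroxy-8-methyl-1,2,4a,5,6,7,8,8a-octahydronaphthalen-6-yl]oxy}-3-methyl-5-oxopent-3-enoic acid | CC[C@@H](C)[C@H]1C=C[C@H]2[C@H](O)[C@H](OC(=O)/C=C(\C)CC(=O)O)C[C@@H](C)[C@@H]2[C@H]1C(C)=O | target

Total step count: 13 steps. Longest linear sequence: 10 steps (steps 1, 2, 3, 6, 7, 8, 9, 11, 12, 13).

Steps most likely to fail

Step 7. What may go wrong: glycol cleavage by the iodine oxidant, or β-elimination of the acyloxy group and acyl migration in the unprotected hydroxy aldehyde before it is olefinated. The fallback sets out from 12 and comes back at 15. Both hydroxyls are silylated (Et3SiOTf, 2,6-lutidine) to 5-tert-butyl 1-[(2S,3R,5R,6E)-5-methyl-1,2-bis(triethylsilyloxy)oct-6-en-3-yl] (2E)-3-methylpent-2-enedioate F1. The primary silyl ether is cleaved selectively (HF·pyridine, pyridine, THF, 0 °C) to 5-tert-butyl 1-[(2S,3R,5R,6E)-1-hydroxy-5-methyl-2-(triethylsilyloxy)oct-6-en-3-yl] (2E)-3-methylpent-2-enedioate F2. Buffered Dess–Martin oxidation gives 5-tert-butyl 1-[(2R,3R,5R,6E)-5-methyl-1-oxo-2-(triethylsilyloxy)oct-6-en-3-yl] (2E)-3-methylpent-2-enedioate F3, and Takai olefination (CrCl2, CHI3) then gives 15 directly, so step 8 is no longer needed.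

Step 12. What may go wrong: low endo (trans-fused) or facial selectivity in the uncatalysed cycloaddition. The fallback sets out from 15 and comes back at 22. Cross-metathesis of 15 with (E)-but-2-enal 1 (ruthenium catalyst of step 9) gives the enal 5-tert-butyl 1-[(1E,3S,4R,6R,7E)-1-iodo-6-methyl-9-oxo-3-(triethylsilyloxy)nona-1,7-dien-4-yl] (2E)-3-methylpent-2-enedioate F4. Negishi coupling with 19 through 20, as in step 11, gives the trienal 5-tert-butyl 1-[(2E,4R,6R,7S,8E,10E,12R)-4,12-dimethyl-1-oxo-7-(triethylsilyloxy)tetradeca-2,8,10-trien-6-yl] (2E)-3-methylpent-2-enedioate F5. An iminium-catalysed intramolecular Diels–Alder reaction, with the enantiomer of the 5-benzyl-2-tert-butyl-3-methylimidazolidin-4-one salt that is matched to the tether stereocentres, should enforce the endo mode under catalyst control and give 5-tert-butyl 1-[(1S,2S,4aR,5S,6R,8R,8aS)-2-[(2R)-butan-2-yl]-1-formyl-8-methyl-5-(triethylsilyloxy)-1,2,4a,5,6,7,8,8a-octahydronaphthalen-6-yl] (2E)-3-methylpent-2-enedioate F6. Aldehyde-selective methyl addition with MeTi(O-i-Pr)3 gives the 1-(1-hydroxyethyl) analogue of F6 (both carbinol epimers) F7, and Dess–Martin oxidation returns ketone 22.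

Step 1. What may go wrong: sluggish attack of the alkyl-substituted alkenyltrifluoroborate on the iminium ion, with competing self-condensation of the enal or eroded enantioselectivity. The fallback sets out from ylide 3 and a new purchased alcohol and comes back at 5. Hg(OAc)2-catalysed vinyl ether exchange of (2R,3E)-pent-3-en-2-ol F8 with ethyl vinyl ether gives (2R,3E)-2-(ethenyloxy)pent-3-ene F9. Its Claisen rearrangement (sealed tube, 130 °C) through the chair transition state with equatorial methyl should transfer chirality and give aldehyde 4, which is treated with ylide 3 as in step 1 to give 5.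

Further compounds
F1 | step 7 | 5-tert-butyl 1-[(2S,3R,5R,6E)-5-methyl-1,2-bis(triethylsilyloxy)oct-6-en-3-yl] (2E)-3-methylpent-2-enedioate | CC[Si](CC)(CC)OC[C@H](O[Si](CC)(CC)CC)[C@H](OC(=O)/C=C(\C)CC(=O)OC(C)(C)C)C[C@@H](C)/C=C/C
F2 | step 7 | 5-tert-butyl 1-[(2S,3R,5R,6E)-1-hydroxy-5-methyl-2-(triethylsilyloxy)oct-6-en-3-yl] (2E)-3-methylpent-2-enedioate | OC[C@H](O[Si](CC)(CC)CC)[C@H](OC(=O)/C=C(\C)CC(=O)OC(C)(C)C)C[C@@H](C)/C=C/C
F3 | step 7 | 5-tert-butyl 1-[(2R,3R,5R,6E)-5-methyl-1-oxo-2-(triethylsilyloxy)oct-6-en-3-yl] (2E)-3-methylpent-2-enedioate | O=C[C@H](O[Si](CC)(CC)CC)[C@H](OC(=O)/C=C(\C)CC(=O)OC(C)(C)C)C[C@@H](C)/C=C/C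
F4 | step 12 | 5-tert-butyl 1-[(1E,3S,4R,6R,7E)-1-iodo-6-methyl-9-oxo-3-(triethylsilyloxy)nona-1,7-dien-4-yl] (2E)-3-methylpent-2-enedioate | I/C=C/[C@H](O[Si](CC)(CC)CC)[C@H](OC(=O)/C=C(\C)CC(=O)OC(C)(C)C)C[C@@H](C)/C=C/C=O
F5 | step 12 | 5-tert-butyl 1-[(2E,4R,6R,7S,8E,10E,12R)-4,12-dimethyl-1-oxo-7-(triethylsilyloxy)tetradeca-2,8,10-trien-6-yl] (2E)-3-methylpent-2-enedioate | CC[C@@H](C)/C=C/C=C/[C@H](O[Si](CC)(CC)CC)[C@H](OC(=O)/C=C(\C)CC(=O)OC(C)(C)C)C[C@@H](C)/C=C/C=O
F6 | step 12 | 5-tert-butyl 1-[(1S,2S,4aR,5S,6R,8R,8aS)-2-[(2R)-butan-2-yl]-1-formyl-8-methyl-5-(triethylsilyloxy)-1,2,4a,5,6,7,8,8a-octahydronaphthalen-6-yl] (2E)-3-methylpent-2-enedioate | CC[C@@H](C)[C@H]1C=C[C@H]2[C@H](O[Si](CC)(CC)CC)[C@H](OC(=O)/C=C(\C)CC(=O)OC(C)(C)C)C[C@@H](C)[C@@H]2[C@H]1C=O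
F7 | step 12 | 1-(1-hydroxyethyl) analogue of F6 (both carbinol epimers) | CC[C@@H](C)[C@H]1C=C[C@H]2[C@H](O[Si](CC)(CC)CC)[C@H](OC(=O)/C=C(\C)CC(=O)OC(C)(C)C)C[C@@H](C)[C@@H]2[C@H]1C(C)O
F8 | step 1 | (2R,3E)-pent-3-en-2-ol | C[C@@H](O)/C=C/C
F9 | step 1 | (2R,3E)-2-(ethenyloxy)pent-3-ene | C[C@@H](OC=C)/C=C/C
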